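The synthesis rests on building ring A by ring expansion of a squarate-derived cyclobutenone. Ring A carries oxygens on C5, C6, C7 and C8a, with the C6 methoxy para to the C8a oxygen, a hydroquinone monoether; C8a, C4a, C5 and C6 are taken from the four squarate carbons and C7–C8 from an alkoxyvinyl group. Heating a 4-methoxy-4-(1-tert-butoxyvinyl)cyclobutenone that already bears the masked C4–C3 chain as a 1,2-dimethoxyvinyl group forms the C8–C8a bond and delivers the fully substituted ring with only the C8a phenol free. tert-Butyl and MOM ethers are chosen so that one mild acid treatment, harmless to the prenyl groups, finishes the flavone.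

Key step: step 3

Assumption: the 1,2-dimethoxyvinyl unit is drawn and named as the Z isomer (both methoxy groups cis), the geometry expected for the lithium reagent. Step 4 erases this double bond, so isomerisation in steps 1–3 would be of no consequence. The target has no stereocentre.

Step 1
Reactants: 1 1,1,2-trimethoxyethane; 2 di-tert-butyl squarate (3,4-di-tert-butoxycyclobut-3-ene-1,2-dione)
Product: 7 3-tert-butoxy-4-[(Z)-1,2-dimethoxyvinyl]cyclobut-3-ene-1,2-dione, via (Z)-1,2-dimethoxyethene 3 (not isolated), via (Z)-1,2-dimethoxyvinyllithium 4 (not isolated), via lithium cyclobutenolate adduct 5 (not isolated), via adduct trifluoroacetate 6 (not isolated)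
Conditions: s-BuLi (2.0 equiv per 1), THF, −78 to −30 °C; then 2, −78 °C; (CF3CO)2O, −78 °C; cold aq. NaHCO3
Reagents that add atoms: none
Why: Base-induced beta-elimination of methoxide and vinylic deprotonation give the alkoxyvinyllithium, which adds 1,2 to one squarate carbonyl; O-trifluoroacetylation then triggers the allylic transposition of squarate adducts, in which the ionised cyclobutenyl cation collapses by loss of isobutene from the tert-butyl oxocarbenium and so unveils the second carbonyl without water while the enol ether is exposed.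

Step 2
Reactants: 7 3-tert-butoxy-4-[(Z)-1,2-dimethoxyvinyl]cyclobut-3-ene-1,2-dione; 8 tert-butyl vinyl ether
Product: 11 3-tert-butoxy-4-(1-tert-butoxyvinyl)-2-[(Z)-1,2-dimethoxyvinyl]-4-methoxycyclobut-2-en-1-one (racemic), via 1-tert-butoxyvinyllithium 9 (not isolated), via lithium alkoxide adduct 10 (not isolated)
Conditions: 8 (excess), t-BuLi, THF, −78 to 0 °C; then 7, −78 °C; MeOTf, −78 to −20 °C; aq. NaHCO3; filtration through Et3N-deactivated silica
Reagents that add atoms: methyl trifluoromethanesulfonate (MeOTf), COS(=O)(=O)C(F)(F)F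
Why: Alpha-lithiation of the vinyl ether and 1,2-addition of the 1-alkoxyvinyllithium should occur at the ketone-like carbonyl next to the tert-butoxy-bearing carbon, because the other carbonyl is deactivated as a vinylogous ester, and the cold tertiary lithium alkoxide is O-methylated in situ (Williamson-type alkylation); the new quaternary stereocentre forms as a racemate and is destroyed in step 3.

Step 3
Reactants: 11 3-tert-butoxy-4-(1-tert-butoxyvinyl)-2-[(Z)-1,2-dimethoxyvinyl]-4-methoxycyclobut-2-en-1-one (racemic)
Product: 14 3,5-di-tert-butoxy-2-[(Z)-1,2-dimethoxyvinyl]-4-methoxyphenol, via dienylketene 12 (not isolated), via cyclohexadienone 13 (not isolated)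
Conditions: PhMe (0.02 M), 110 °C, Ar
Reagents that add atoms: none
Why: Thermal conrotatory 4-electron ring opening breaks the bond between the carbonyl carbon and the methoxy-bearing sp3 carbon of 11 and gives dienylketene 12; its ketene carbon and the terminal CH2 of the tert-butoxyvinyl group then join in a disrotatory 6-electron electrocyclization (the future C8a–C8 bond) to dienone 13, which tautomerizes to phenol 14. The closest known reaction type is the Moore rearrangement of 4-alkenyl-4-alkoxycyclobutenones to hydroquinone monoethers. The one ring formed, ring A, is closed in a 6π electrocyclic mode across the ketene carbon and the vinyl terminus, not by an ionic cyclization. No stereocentre is created, and the racemic quaternary centre of 11 disappears. The selectivity needed is outward rotation of the 4-methoxy group in the ring opening, which the lone-pair donor on the sp3 carbon enforces, so that the alkoxyvinyl group turns inward toward the ketene; the positions of all ring A substituents then follow from connectivity, the ketene carbon becoming C8a with the only free hydroxyl.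

Step 4
Reactants: 14 3,5-di-tert-butoxy-2-[(Z)-1,2-dimethoxyvinyl]-4-methoxyphenol
Product: 15 1-(2,4-di-tert-butoxy-6-hydroxy-3-methoxyphenyl)-2-methoxyethan-1-one
Conditions: aq. HCl (0.5 M), THF, 0 °C to rt
Reagents that add atoms: water, O
Why: Acid-catalysed enol ether hydrolysis: protonation at the terminal CH(OMe) carbon gives the aryl- and methoxy-stabilised oxocarbenium ion, water adds and methanol leaves to give the omega-methoxy ketone, while aryl tert-butyl ethers tolerate cold dilute aqueous acid.

Step 5
Reactants: 16 methyl 4-hydroxy-3,5-diiodobenzoate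
Product: 17 methyl 3,5-diiodo-4-(methoxymethoxy)benzoate
Conditions: MOMCl, K2CO3, acetone, 0 °C to rt
Reagents that add atoms: chloromethyl methyl ether (MOMCl), COCCl
Why: Williamson etherification of the acidic, iodine-flanked phenoxide with the reactive alpha-chloro ether masks the phenol as an acetal that survives palladium, base and carbodiimide chemistry.

Step 6
Reactants: 17 methyl 3,5-diiodo-4-(methoxymethoxy)benzoate; 18 tributyl(3-methylbut-2-en-1-yl)stannane
Product: 19 methyl 4-(methoxymethoxy)-3,5-bis(3-methylbut-2-en-1-yl)benzoate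
Conditions: Pd(PPh3)4 (cat.), DMF, 90 °C; aq. KF work-up
Reagents that add atoms: none
Why: Double Stille coupling: oxidative addition of zerovalent palladium into each C–I bond, transmetalation from tin and reductive elimination at the less hindered allyl terminus should give the linear 3-methylbut-2-enyl groups.

Step 7
Reactants: 19 methyl 4-(methoxymethoxy)-3,5-bis(3-methylbut-2-en-1-yl)benzoate
Product: 20 4-(methoxymethoxy)-3,5-bis(3-methylbut-2-en-1-yl)benzoic acid
Conditions: LiOH·H2O, THF/MeOH/H2O, 50 °C; then cold dilute HCl to pH 4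
Reagents that add atoms: lithium hydroxide, [Li+].[OH-]
Why: Saponification (base-mediated acyl substitution) of the unhindered methyl ester; the MOM acetal and the prenyl alkenes are inert to hydroxide and to a brief cold acidification.

Step 8
Reactants: 15 1-(2,4-di-tert-butoxy-6-hydroxy-3-methoxyphenyl)-2-methoxyethan-1-one; 20 4-(methoxymethoxy)-3,5-bis(3-methylbut-2-en-1-yl)benzoic acid
Product: 21 3,5-di-tert-butoxy-4-methoxy-2-(methoxyacetyl)phenyl 4-(methoxymethoxy)-3,5-bis(3-methylbut-2-en-1-yl)benzoate
Conditions: DCC, DMAP (cat.), CH2Cl2, 0 °C to rt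
Reagents that add atoms: none
Why: Steglich esterification: the acylpyridinium formed from 20 acylates the phenol of 15, which avoids an acid chloride and the HCl that would endanger the MOM and prenyl groups.

Step 9
Reactants: 21 3,5-di-tert-butoxy-4-methoxy-2-(methoxyacetyl)phenyl 4-(methoxymethoxy)-3,5-bis(3-methylbut-2-en-1-yl)benzoate
Product: 22 1-(2,4-di-tert-butoxy-6-hydroxy-3-methoxyphenyl)-2-methoxy-3-[4-(methoxymethoxy)-3,5-bis(3-methylbut-2-en-1-yl)phenyl]propane-1,3-dione (racemic)
Conditions: LiN(SiMe3)2 (2.5 equiv), THF, −78 °C to rt; AcOH quench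
Reagents that add atoms: none
Why: Baker–Venkataraman rearrangement: the alpha-methoxy ketone enolate attacks the neighbouring aryl ester through a six-membered transition state and the aroyl group shifts from O to C, giving the 1,3-diketone, whose C2 stereocentre is racemic and disappears in step 10.

Step 10
Reactants: 22 1-(2,4-di-tert-butoxy-6-hydroxy-3-methoxyphenyl)-2-methoxy-3-[4-(methoxymethoxy)-3,5-bis(3-methylbut-2-en-1-yl)phenyl]propane-1,3-dione (racemic)
Product: 24 5,7-dihydroxy-2-[4-hydroxy-3,5-bis(3-methylbut-2-en-1-yl)phenyl]-3,6-dimethoxy-4H-chromen-4-one (target CNP0236361.0), via protected flavone 23 (not isolated)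
Conditions: HCl (about 1 M) in MeOH/THF, rt, then 45 °C
Reagents that add atoms: none
Why: Acid-catalysed cyclodehydration: the only free phenol, the C8a hydroxyl, adds to the aroyl carbonyl and water is lost to give chromenone 23 at room temperature, after which warming should remove the two tert-butyl ethers (E1 loss of isobutene, eased by conjugation of both oxygens with the C4 carbonyl) and the MOM acetal under conditions that prenyl groups routinely survive.

Compound list
1 | 1,1,2-trimethoxyethane | COCC(OC)OC | starting material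
2 | di-tert-butyl squarate (3,4-di-tert-butoxycyclobut-3-ene-1,2-dione) | CC(C)(C)OC1=C(OC(C)(C)C)C(=O)C1=O | starting material
3 | (Z)-1,2-dimethoxyethene | CO/C=C\OC | intermediate
4 | (Z)-1,2-dimethoxyvinyllithium | CO/C=C(\OC)[Li] | intermediate
5 | lithium 2,3-di-tert-butoxy-1-[(Z)-1,2-dimethoxyvinyl]-4-oxocyclobut-2-en-1-olate (racemic) | CO/C=C(\OC)C1([O-])C(OC(C)(C)C)=C(OC(C)(C)C)C1=O.[Li+] | intermediate
6 | 2,3-di-tert-butoxy-1-[(Z)-1,2-dimethoxyvinyl]-4-oxocyclobut-2-en-1-yl trifluoroacetate (racemic) | CO/C=C(\OC)C1(OC(=O)C(F)(F)F)C(OC(C)(C)C)=C(OC(C)(C)C)C1=O | intermediate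
7 | 3-tert-butoxy-4-[(Z)-1,2-dimethoxyvinyl]cyclobut-3-ene-1,2-dione | CO/C=C(\OC)C1=C(OC(C)(C)C)C(=O)C1=O | intermediate
8 | tert-butyl vinyl ether | C=COC(C)(C)C | starting material
9 | 1-tert-butoxyvinyllithium | [Li]C(=C)OC(C)(C)C | intermediate
10 | lithium 2-tert-butoxy-1-(1-tert-butoxyvinyl)-3-[(Z)-1,2-dimethoxyvinyl]-4-oxocyclobut-2-en-1-olate (racemic) | CO/C=C(\OC)C1=C(OC(C)(C)C)C([O-])(C(=C)OC(C)(C)C)C1=O.[Li+] | intermediate
11 | 3-tert-butoxy-4-(1-tert-butoxyvinyl)-2-[(Z)-1,2-dimethoxyvinyl]-4-methoxycyclobut-2-en-1-one (racemic) | CO/C=C(\OC)C1=C(OC(C)(C)C)C(OC)(C(=C)OC(C)(C)C)C1=O | intermediate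
12 | (3Z)-3,5-di-tert-butoxy-2-[(Z)-1,2-dimethoxyvinyl]-4-methoxyhexa-1,3,5-trien-1-one (dienylketene) | CO/C=C(\OC)C(=C=O)/C(OC(C)(C)C)=C(/OC)C(=C)OC(C)(C)C | intermediate
13 | 3,5-di-tert-butoxy-2-[(Z)-1,2-dimethoxyvinyl]-4-methoxycyclohexa-2,4-dien-1-one | CO/C=C(\OC)C1=C(OC(C)(C)C)C(OC)=C(OC(C)(C)C)CC1=O | intermediate
14 | 3,5-di-tert-butoxy-2-[(Z)-1,2-dimethoxyvinyl]-4-methoxyphenol | CO/C=C(\OC)c1c(O)cc(OC(C)(C)C)c(OC)c1OC(C)(C)C | intermediate
15 | 1-(2,4-di-tert-butoxy-6-hydroxy-3-methoxyphenyl)-2-methoxyethan-1-one | COCC(=O)c1c(O)cc(OC(C)(C)C)c(OC)c1OC(C)(C)C | intermediate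
16 | methyl 4-hydroxy-3,5-diiodobenzoate | COC(=O)c1cc(I)c(O)c(I)c1 | starting material
17 | methyl 3,5-diiodo-4-(methoxymethoxy)benzoate | COCOc1c(I)cc(cc1I)C(=O)OC | intermediate
18 | tributyl(3-methylbut-2-en-1-yl)stannane | CCCC[Sn](CCCC)(CCCC)CC=C(C)C | starting material
19 | methyl 4-(methoxymethoxy)-3,5-bis(3-methylbut-2-en-1-yl)benzoate | COCOc1c(CC=C(C)C)cc(cc1CC=C(C)C)C(=O)OC | intermediate
20 | 4-(methoxymethoxy)-3,5-bis(3-methylbut-2-en-1-yl)benzoic acid | COCOc1c(CC=C(C)C)cc(cc1CC=C(C)C)C(=O)O | intermediate
21 | 3,5-di-tert-butoxy-4-methoxy-2-(methoxyacetyl)phenyl 4-(methoxymethoxy)-3,5-bis(3-methylbut-2-en-1-yl)benzoate | COCC(=O)c1c(OC(=O)c2cc(CC=C(C)C)c(OCOC)c(CC=C(C)C)c2)cc(OC(C)(C)C)c(OC)c1OC(C)(C)C | intermediate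
22 | 1-(2,4-di-tert-butoxy-6-hydroxy-3-methoxyphenyl)-2-methoxy-3-[4-(methoxymethoxy)-3,5-bis(3-methylbut-2-en-1-yl)phenyl]propane-1,3-dione (racemic) | COCOc1c(CC=C(C)C)cc(cc1CC=C(C)C)C(=O)C(OC)C(=O)c1c(O)cc(OC(C)(C)C)c(OC)c1OC(C)(C)C | intermediate
23 | 5,7-di-tert-butoxy-3,6-dimethoxy-2-[4-(methoxymethoxy)-3,5-bis(3-methylbut-2-en-1-yl)phenyl]-4H-chromen-4-one | COCOc1c(CC=C(C)C)cc(cc1CC=C(C)C)-c1oc2cc(OC(C)(C)C)c(OC)c(OC(C)(C)C)c2c(=O)c1OC | intermediate
24 | 5,7-dihydroxy-2-[4-hydroxy-3,5-bis(3-methylbut-2-en-1-yl)phenyl]-3,6-dimethoxy-4H-chromen-4-one | COc1c(O)cc2oc(-c3cc(CC=C(C)C)c(O)c(CC=C(C)C)c3)c(OC)c(=O)c2c1O | target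

Total step count: 10. Longest linear sequence: 7 steps (steps 1, 2, 3, 4, 8, 9, 10); the ring B acid is made in the three-step branch 5–7.

Steps most likely to fail

Step 1. The cation formed in the transposition is also stabilised by the side-chain methoxy group, so it may be captured at the side-chain carbon, or the enol ether may hydrolyse on work-up. Lithium methoxide from the elimination may also exchange a tert-butoxy group of the squarate. The fallback avoids any cationic intermediate and sets out from 4. Quenching 4 with Bu3SnCl should give (E)-tributyl(1,2-dimethoxyvinyl)stannane F1, which can be purified free of lithium methoxide. A Stille coupling of this stannane with 3-tert-butoxy-4-chlorocyclobut-3-ene-1,2-dione F2 (from commercial 3,4-dichlorocyclobut-3-ene-1,2-dione, one equivalent of tert-butanol and 2,6-lutidine), using Pd2(dba)3 and tri(2-furyl)phosphine in dioxane, should replace the chlorine directly and come back to the route at 7.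

Step 2. The hindered tertiary lithium alkoxide may be methylated incompletely, or may open its ring if it warms before it is trapped, and part of the organolithium may add at the vinylogous-ester carbonyl. The fallback separates addition from alkylation and sets out from 10. Quenching with aqueous NH4Cl at −78 °C instead of adding methyl triflate should give 3-tert-butoxy-4-(1-tert-butoxyvinyl)-2-[(Z)-1,2-dimethoxyvinyl]-4-hydroxycyclobut-2-en-1-one F3, which can be purified and checked for regiochemistry. Neutral Purdie methylation (MeI, Ag2O, K2CO3, MeCN, rt) then comes back to the route at 11.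

Step 10. Under protic acid a prenyl side chain may cyclise onto the freed 4'-hydroxyl to give a chroman, and loss of the C5 tert-butyl group before ring closure would allow closure through the wrong phenol. The fallback sets out from 22 and separates ring closure from unmasking. Ring closure in NaOAc-buffered AcOH at 80 °C should give 23, which is isolated. Me3SiOTf with 2,6-lutidine in CH2Cl2 at 0 °C should then exchange the tert-butyl and MOM groups for silyl groups without free acid, giving 2-[3,5-bis(3-methylbut-2-en-1-yl)-4-(trimethylsilyloxy)phenyl]-3,6-dimethoxy-5,7-bis(trimethylsilyloxy)-4H-chromen-4-one F4. K2CO3 in MeOH at rt removes the silyl groups and comes back to the route at 24.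

Further compounds
F1 | step 1 | (E)-tributyl(1,2-dimethoxyvinyl)stannane | CO/C=C(\OC)[Sn](CCCC)(CCCC)CCCC
F2 | step 1 | 3-tert-butoxy-4-chlorocyclobut-3-ene-1,2-dione | CC(C)(C)OC1=C(Cl)C(=O)C1=O
F3 | step 2 | 3-tert-butoxy-4-(1-tert-butoxyvinyl)-2-[(Z)-1,2-dimethoxyvinyl]-4-hydroxycyclobut-2-en-1-one (racemic) | CO/C=C(\OC)C1=C(OC(C)(C)C)C(O)(C(=C)OC(C)(C)C)C1=O
F4 | step 10 | 2-[3,5-bis(3-methylbut-2-en-1-yl)-4-(trimethylsilyloxy)phenyl]-3,6-dimethoxy-5,7-bis(trimethylsilyloxy)-4H-chromen-4-one | COc1c(O[Si](C)(C)C)cc2oc(-c3cc(CC=C(C)C)c(O[Si](C)(C)C)c(CC=C(C)C)c3)c(OC)c(=O)c2c1O[Si](C)(C)C
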